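## Retrosynthetic overview

- Feature: in the pyranone ring (O1–C2–C3–C4–C4a–C8a) C2 carries a methyl group and is bound to the aryl oxygen O1, and C3 carries a methyl group and is alpha to the C4 ketone on C4a. The C2–C3 bond is therefore cut to a C3 carbenoid and the O–CH2 of an ethyl ether on C8a.
- Target 24 ⇐ tricyclic lactone 23 (O5 and the acid tied as a six-membered lactone) ⇐ diazoketone 22 by rhodium carbenoid C–H insertion, which closes the pyranone last and sets both methyl centres.
- 22 ⇐ ethyl ketone 18 (diazo transfer) ⇐ (4R)-dihydrocoumarin 9: allyl to C6 by Claisen rearrangement from O5, propanoyl to the last free position C8, allyl to prenyl by cross-metathesis.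
- 9 ⇐ coumarin 5 by copper hydride asymmetric conjugate reduction (sets C4) ⇐ Pechmann condensation of phloroglucinol with ethyl 3-oxooctanoate, then O7 ethylation.
- Ring order: arene (bought), lactone ring (step 1), pyranone ring (step 11); the lactone is opened in step 12.

Key step: step 11

Assumption: (S)-DTBM-SEGPHOS in step 4 and Rh2(S-PTTL)4 in step 11 are taken to give the configurations drawn; each sense of induction would be checked on the first run and the mirror-image ligand used if it proves opposite.

## Route

Step 1
Reactants: 1 phloroglucinol; 2 ethyl 3-oxooctanoate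
Product: 3 5,7-dihydroxy-4-pentylcoumarin
Conditions: CF3SO3H (neat), 0 °C → rt
Reagents that add atoms: ethyl 3-oxooctanoate (2), CCCCCC(=O)CC(=O)OCC
Why: Pechmann condensation (acid-promoted transesterification, ring hydroxyalkylation and dehydration), which can give only one coumarin because all three ring positions of phloroglucinol are equivalent.

Step 2
Reactants: 3 5,7-dihydroxy-4-pentylcoumarin; 4 iodoethane
Product: 5 7-ethoxy-5-hydroxy-4-pentylcoumarin
Conditions: EtI (1.05 equiv), K2CO3 (1.1 equiv), acetone, rt → 40 °C
Reagents that add atoms: iodoethane, CCI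
Why: Williamson etherification with one equivalent of halide, expected at O7 because the 7-OH is the more acidic phenol (para-quinoid conjugation with the lactone carbonyl) and the 5-OH is shielded by the peri pentyl group on C4, with the bis-ether and the O5 isomer removed by chromatography.

Step 3
Reactants: 5 7-ethoxy-5-hydroxy-4-pentylcoumarin; 6 tert-butyldimethylsilyl chloride
Product: 7 5-(tert-butyldimethylsilyloxy)-7-ethoxy-4-pentylcoumarin
Conditions: TBSCl, imidazole, DMF, 40 °C
Reagents that add atoms: tert-butyldimethylsilyl chloride, CC(C)(C)[Si](C)(C)Cl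
Why: Imidazole-promoted silylation of the remaining phenol, so that no acidic O–H quenches the copper hydride of step 4.

Step 4
Reactants: 7 5-(tert-butyldimethylsilyloxy)-7-ethoxy-4-pentylcoumarin
Product: 9 (4R)-7-ethoxy-5-hydroxy-4-pentylchroman-2-one, via TBS-protected dihydrocoumarin 8 (not isolated)
Conditions: Cu(OAc)2·H2O (3 mol%), (S)-DTBM-SEGPHOS (3.3 mol%), (EtO)2MeSiH (2 equiv), t-BuOH (1.1 equiv), toluene, 0 °C → rt; crude 8, then TBAF, AcOH, THF, 0 °C
Reagents that add atoms: none
Why: Asymmetric conjugate reduction of the beta,beta-disubstituted unsaturated lactone by a bisphosphine-ligated copper hydride (monovalent copper), in which the chiral ligand selects the face of C4 that receives hydride and so sets the (4R) centre, tert-butanol protonates the copper enolate, the limited amount of silane guards against reduction of the lactone carbonyl, and buffered fluoride then cleaves the silyl ether without opening the lactone.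

Step 5
Reactants: 9 (4R)-7-ethoxy-5-hydroxy-4-pentylchroman-2-one; 10 allyl bromide
Product: 11 (4R)-5-(allyloxy)-7-ethoxy-4-pentylchroman-2-one
Conditions: allyl bromide, K2CO3, acetone, 50 °C
Reagents that add atoms: allyl bromide, C=CCBr
Why: Williamson O-allylation of the single phenol, safe against lactone migration because the open form of 9 has two equivalent ortho oxygens, so ring opening and reclosure can only return the same compound.

Step 6
Reactants: 11 (4R)-5-(allyloxy)-7-ethoxy-4-pentylchroman-2-one
Product: 12 (4R)-6-allyl-7-ethoxy-5-hydroxy-4-pentylchroman-2-one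
Conditions: PhNEt2 (dilute), 190 °C, argon
Reagents that add atoms: none
Why: Aromatic Claisen rearrangement ([3,3]-sigmatropic shift, then tautomerisation of the ortho-dienone), regiospecific because C6 is the only free ortho position of O5 (the other is the ring-fusion carbon C4a), with the C4 centre untouched by the neutral thermal conditions.

Step 7
Reactants: 12 (4R)-6-allyl-7-ethoxy-5-hydroxy-4-pentylchroman-2-one; 13 iodomethane
Product: 14 (4R)-6-allyl-7-ethoxy-5-methoxy-4-pentylchroman-2-one
Conditions: MeI (5 equiv), K2CO3 (anhydrous), acetone, 40 °C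
Reagents that add atoms: iodomethane, CI
Why: Williamson methylation of the hindered phenol under anhydrous conditions, in which the lactone stays on O1 because its carbonyl carbon cannot reach the meta-related O5 within one molecule.

Step 8
Reactants: 14 (4R)-6-allyl-7-ethoxy-5-methoxy-4-pentylchroman-2-one; 15 propanoyl chloride
Product: 16 (4R)-6-allyl-7-ethoxy-5-methoxy-4-pentyl-8-propanoylchroman-2-one
Conditions: EtCOCl, SnCl4, CH2Cl2, −40 → 0 °C
Reagents that add atoms: propanoyl chloride, CCC(=O)Cl
Why: Friedel–Crafts acylation at C8, the only aromatic C–H left and activated by the ortho ethoxy and para methoxy groups, with a mild Lewis acid at low temperature so that the monosubstituted allyl alkene, a far weaker nucleophile than the arene, should be left alone.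

Step 9
Reactants: 16 (4R)-6-allyl-7-ethoxy-5-methoxy-4-pentyl-8-propanoylchroman-2-one; 17 2-methylbut-2-ene
Product: 18 (4R)-7-ethoxy-5-methoxy-6-(3-methylbut-2-enyl)-4-pentyl-8-propanoylchroman-2-one
Conditions: second-generation Grubbs catalyst (5 mol%), 2-methylbut-2-ene/CH2Cl2, 40 °C
Reagents that add atoms: 2-methylbut-2-ene, CC=C(C)C
Why: Olefin cross-metathesis of the terminal allyl group with an excess of 2-methylbut-2-ene, a standard allyl-to-prenyl conversion driven by loss of propene and tolerant of the ketone and the lactone.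

Step 10
Reactants: 18 (4R)-7-ethoxy-5-methoxy-6-(3-methylbut-2-enyl)-4-pentyl-8-propanoylchroman-2-one; 19 2,2,2-trifluoroethyl trifluoroacetate; 20 4-acetamidobenzenesulfonyl azide
Product: 22 (4R)-8-(2-diazopropanoyl)-7-ethoxy-5-methoxy-6-(3-methylbut-2-enyl)-4-pentylchroman-2-one, via trifluoroacetyl diketone 21 (not isolated)
Conditions: LiN(SiMe3)2 (1.05 equiv), THF, −78 °C; CF3CO2CH2CF3, −78 °C; 5% aq. HCl; crude 21, then 4-acetamidobenzenesulfonyl azide, Et3N, MeCN, 0 °C → rt
Reagents that add atoms: 4-acetamidobenzenesulfonyl azide (the two diazo nitrogens), CC(=O)Nc1ccc(cc1)S(=O)(=O)N=[N+]=[N-]; 2,2,2-trifluoroethyl trifluoroacetate (trifluoroacetyl group of 21 only, lost again), FC(F)(F)COC(=O)C(F)(F)F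
Why: Detrifluoroacetylative diazo transfer (Danheiser variant of the Regitz reaction), in which the ethyl ketone, a stronger C–H acid than the lactone CH2, is enolised first and C-trifluoroacetylated, and the resulting 2-methyl-1,3-diketone takes the diazo group from the sulfonyl azide with loss of the trifluoroacetyl group onto the sulfonamide.

Step 11
Reactants: 22 (4R)-8-(2-diazopropanoyl)-7-ethoxy-5-methoxy-6-(3-methylbut-2-enyl)-4-pentylchroman-2-one
Product: 23 (4R,8S,9R)-5-methoxy-8,9-dimethyl-6-(3-methylbut-2-enyl)-4-pentyl-3,4,8,9-tetrahydro-2H,10H-pyrano[2,3-f]chromene-2,10-dione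
Conditions: Rh2(S-PTTL)4 (dirhodium tetrakis[N-phthaloyl-(S)-tert-leucinate], 2 mol%), toluene, −60 → −20 °C, slow addition of 22
Reagents that add atoms: none
Why: Loss of N2 from 22 at the dirhodium centre gives an electrophilic divalent rhodium carbenoid at the carbon that becomes C9 (C3 of the chromanone), which inserts into one C–H bond of the neighbouring O–CH2CH3 group through a three-centre, hydride-transfer-like transition state stabilised by the ether oxygen lone pair. The closest known reaction type is the chiral dirhodium tetracarboxylate C–H insertion of ortho-alkoxyaryl 2-diazopropanoyl ketones to cis-2,3-disubstituted chroman-4-ones, applied here to a plain ethyl ether. The pyranone ring is closed by the C8–C9 bond in a 1,6-C–H insertion, the six-membered mode being the only one open because the 1,5-position is the ether oxygen itself. C8 is set by which diastereotopic hydrogen of the OCH2 group is replaced (with retention), a choice made by the phthalimido wall of the tert-leucinate ligands; C9 is set in the same event, the compact transition state placing the C8 methyl away from the ligands and so cis to the C9 methyl, while the remote C4 centre has no say. The step needs chemoselectivity over 1,2-hydride migration from the carbenoid methyl group (held back by the bulky carboxylates and the low temperature), over ylide formation at O7 (reversible, ethyl being a poor migrating group) and over attack elsewhere, and the substrate secures the last: the prenyl alkene and the methoxy group are meta and para to the acyl carbon and cannot reach the carbenoid, and the second ortho oxygen is an acylated lactone oxygen with no O–H or activated C–H. The neutral, aprotic conditions should leave the epimerisable C9 centre as formed.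

Step 12
Reactants: 23 (4R,8S,9R)-5-methoxy-8,9-dimethyl-6-(3-methylbut-2-enyl)-4-pentyl-3,4,8,9-tetrahydro-2H,10H-pyrano[2,3-f]chromene-2,10-dione
Product: 24 (3R)-3-[(2S,3R)-5-hydroxy-7-methoxy-2,3-dimethyl-8-(3-methylbut-2-enyl)-4-oxochroman-6-yl]octanoic acid
Conditions: LiOH·H2O (2.5 equiv), THF/H2O (3:1), 0 °C; then cold 1 M HCl to pH 3
Reagents that add atoms: water (delivered as LiOH), O
Why: Saponification of the aryl lactone, which hydroxide should attack much faster than it removes the hindered C9–H next to the ketone, so the cis-(2S,3R) centres should survive, the phenoxide released ortho to the ketone further damps enolisation, and after cold acidification the ketone-chelated 5-OH should not relactonise.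

## Compound list

1 | phloroglucinol | Oc1cc(O)cc(O)c1 | starting material
2 | ethyl 3-oxooctanoate | CCCCCC(=O)CC(=O)OCC | starting material
3 | 5,7-dihydroxy-4-pentylcoumarin | CCCCCC1=CC(=O)Oc2cc(O)cc(O)c21 | intermediate
4 | iodoethane | CCI | starting material
5 | 7-ethoxy-5-hydroxy-4-pentylcoumarin | CCCCCC1=CC(=O)Oc2cc(OCC)cc(O)c21 | intermediate
6 | tert-butyldimethylsilyl chloride | CC(C)(C)[Si](C)(C)Cl | starting material
7 | 5-(tert-butyldimethylsilyloxy)-7-ethoxy-4-pentylcoumarin | CCCCCC1=CC(=O)Oc2cc(OCC)cc(O[Si](C)(C)C(C)(C)C)c21 | intermediate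
8 | (4R)-5-(tert-butyldimethylsilyloxy)-7-ethoxy-4-pentylchroman-2-one | CCCCC[C@H]1c2c(OC(=O)C1)cc(OCC)cc2O[Si](C)(C)C(C)(C)C | intermediate (not isolated)
9 | (4R)-7-ethoxy-5-hydroxy-4-pentylchroman-2-one | CCCCC[C@H]1c2c(OC(=O)C1)cc(OCC)cc2O | intermediate
10 | allyl bromide | C=CCBr | starting material
11 | (4R)-5-(allyloxy)-7-ethoxy-4-pentylchroman-2-one | CCCCC[C@H]1c2c(OC(=O)C1)cc(OCC)cc2OCC=C | intermediate
12 | (4R)-6-allyl-7-ethoxy-5-hydroxy-4-pentylchroman-2-one | CCCCC[C@H]1c2c(OC(=O)C1)cc(OCC)c(CC=C)c2O | intermediate
13 | iodomethane | CI | starting material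
14 | (4R)-6-allyl-7-ethoxy-5-methoxy-4-pentylchroman-2-one | CCCCC[C@H]1c2c(OC(=O)C1)cc(OCC)c(CC=C)c2OC | intermediate
15 | propanoyl chloride | CCC(=O)Cl | starting material
16 | (4R)-6-allyl-7-ethoxy-5-methoxy-4-pentyl-8-propanoylchroman-2-one | CCCCC[C@H]1c2c(OC(=O)C1)c(C(=O)CC)c(OCC)c(CC=C)c2OC | intermediate
17 | 2-methylbut-2-ene | CC=C(C)C | starting material
18 | (4R)-7-ethoxy-5-methoxy-6-(3-methylbut-2-enyl)-4-pentyl-8-propanoylchroman-2-one | CCCCC[C@H]1c2c(OC(=O)C1)c(C(=O)CC)c(OCC)c(CC=C(C)C)c2OC | intermediate
19 | 2,2,2-trifluoroethyl trifluoroacetate | FC(F)(F)COC(=O)C(F)(F)F | starting material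
20 | 4-acetamidobenzenesulfonyl azide | CC(=O)Nc1ccc(cc1)S(=O)(=O)N=[N+]=[N-] | starting material
21 | (4R)-7-ethoxy-5-methoxy-6-(3-methylbut-2-enyl)-4-pentyl-8-(4,4,4-trifluoro-2-methyl-3-oxobutanoyl)chroman-2-one (both epimers at the diketone carbon) | CCCCC[C@H]1c2c(OC(=O)C1)c(C(=O)C(C)C(=O)C(F)(F)F)c(OCC)c(CC=C(C)C)c2OC | intermediate (not isolated)
22 | (4R)-8-(2-diazopropanoyl)-7-ethoxy-5-methoxy-6-(3-methylbut-2-enyl)-4-pentylchroman-2-one | CCCCC[C@H]1c2c(OC(=O)C1)c(C(=O)C(C)=[N+]=[N-])c(OCC)c(CC=C(C)C)c2OC | intermediate
23 | (4R,8S,9R)-5-methoxy-8,9-dimethyl-6-(3-methylbut-2-enyl)-4-pentyl-3,4,8,9-tetrahydro-2H,10H-pyrano[2,3-f]chromene-2,10-dione (O5 lactone of the target acid, cis-dimethyl) | CCCCC[C@H]1c2c(OC(=O)C1)c1c(c(CC=C(C)C)c2OC)O[C@@H](C)[C@@H](C)C1=O | intermediate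
24 | (3R)-3-[(2S,3R)-5-hydroxy-7-methoxy-2,3-dimethyl-8-(3-methylbut-2-enyl)-4-oxochroman-6-yl]octanoic acid (CNP0217102.1) | CCCCC[C@H](CC(=O)O)c1c(O)c2c(c(CC=C(C)C)c1OC)O[C@@H](C)[C@@H](C)C2=O | target

## Step count and risks

Total step count: 12. Longest linear sequence: 12 steps (1 → 24).

Steps most likely to fail:

1. Step 11. The carbenoid may be lost to 1,2-hydride migration from its methyl group before it inserts into the weakly activated ether C–H bond, or the two diastereotopic hydrogens may be poorly told apart. Fallback, from 18: chelation-directed cleavage of the ethyl ether ortho to the ketone (BCl3, CH2Cl2, −78 °C) should give the phenol (4R)-7-hydroxy-5-methoxy-6-(3-methylbut-2-enyl)-4-pentyl-8-propanoylchroman-2-one F1. Kostanecki–Robinson annulation (Ac2O, NaOAc, 140 °C) should then give the 2,3-dimethylchromone (4R)-5-methoxy-8,9-dimethyl-6-(3-methylbut-2-enyl)-4-pentyl-3,4-dihydro-2H,10H-pyrano[2,3-f]chromene-2,10-dione F2. Asymmetric conjugate reduction of the chromone with a DTBM-SEGPHOS copper hydride ((EtO)2MeSiH, t-BuOH, toluene) would set C8 under ligand control, and kinetic protonation of the enolate anti to the C8 methyl group should give the cis isomer, which returns to 23.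

2. Step 8. The acylium and Lewis acid may attack the allyl alkene, or substitution at the crowded last ring position may stall. Fallback, from 14: Rieche formylation (Cl2CHOMe, TiCl4, CH2Cl2, −78 °C), which uses a small and very reactive electrophile at low temperature, should give the aldehyde (4R)-6-allyl-7-ethoxy-5-methoxy-2-oxo-4-pentylchromane-8-carbaldehyde F3. Addition of Et2Zn in the presence of Ti(OiPr)4 (toluene, −20 °C), which spares the lactone, should give the alcohol (4R)-6-allyl-7-ethoxy-8-(1-hydroxypropyl)-5-methoxy-4-pentylchroman-2-one F4 as both carbinol epimers. Dess–Martin oxidation returns to 16.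

3. Step 10. The lithium amide may also deprotonate the lactone CH2, leading to acylation at C3 or to ring opening. Fallback, from 18: soft enolisation with TMSOTf and Et3N (CH2Cl2, 0 °C), to which the lactone should be inert, would give the silyl enol ether (4R)-7-ethoxy-5-methoxy-6-(3-methylbut-2-enyl)-4-pentyl-8-[1-(trimethylsilyloxy)prop-1-enyl]chroman-2-one F5. C-acylation of F5 with trifluoroacetic anhydride (CH2Cl2, 0 °C) should give diketone 21, where the route is rejoined.

## Further compounds

F1 | step 11 | (4R)-7-hydroxy-5-methoxy-6-(3-methylbut-2-enyl)-4-pentyl-8-propanoylchroman-2-one | CCCCC[C@H]1c2c(OC(=O)C1)c(C(=O)CC)c(O)c(CC=C(C)C)c2OC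
F2 | step 11 | (4R)-5-methoxy-8,9-dimethyl-6-(3-methylbut-2-enyl)-4-pentyl-3,4-dihydro-2H,10H-pyrano[2,3-f]chromene-2,10-dione | CCCCC[C@H]1c2c(OC(=O)C1)c1c(c(CC=C(C)C)c2OC)OC(C)=C(C)C1=O
F3 | step 8 | (4R)-6-allyl-7-ethoxy-5-methoxy-2-oxo-4-pentylchromane-8-carbaldehyde | CCCCC[C@H]1c2c(OC(=O)C1)c(C=O)c(OCC)c(CC=C)c2OC
F4 | step 8 | (4R)-6-allyl-7-ethoxy-8-(1-hydroxypropyl)-5-methoxy-4-pentylchroman-2-one | CCCCC[C@H]1c2c(OC(=O)C1)c(C(O)CC)c(OCC)c(CC=C)c2OC
F5 | step 10 | (4R)-7-ethoxy-5-methoxy-6-(3-methylbut-2-enyl)-4-pentyl-8-[1-(trimethylsilyloxy)prop-1-enyl]chroman-2-one | CCCCC[C@H]1c2c(OC(=O)C1)c(C(O[Si](C)(C)C)=CC)c(OCC)c(CC=C(C)C)c2OC
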